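**Retrosynthetic overview**
1. Target ⇐ C14 triethylsilyl ether of the complete germacranolide (one-flask desilylation/oxidation); the ten-membered ring is formed last, by ring-closing metathesis at C4=C5.
2. Metathesis substrate ⇐ α-methylene-γ-butyrolactone (the first permanent ring) from allylboration of acrolein with a γ-substituted 2-(methoxycarbonyl)allylboronate; C8 controls C6 and C7.
3. Allylboronate ⇐ γ-acyloxy ynoate (conjugate hydroalumination, CH2Bpin transfer) ⇐ chelation-controlled addition of methyl propiolate to a lactol; C9 controls C8.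
4. Lactol ⇐ α-hydroxy-β-alkylidene butyrolactone (temporary ring) ⇐ proline-catalysed dienamine aldol/isomerisation of a γ-enolisable enal with ethyl glyoxylate; this sets C9 (first stereocentre) and the E-configured C1=C10 unit.
5. Enal ⇐ cross-metathesis of 2-methylhexa-1,5-diene with crotonaldehyde.

Assumption: positions are labelled by germacrane numbering (ring C1–C10; lactone C11–C13 with the ring oxygen on C6; C14 = aldehyde carbon on C10; C15 = methyl on C4; target 6R,7S,8S,9S, CHO trans to C2, C4=C5 Z), and the dienamine step is taken to follow the usual Houk–List facial sense, hence D-proline.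

**Step 1**
Reactants: 1 2-methylhexa-1,5-diene; 2 (E)-but-2-enal (crotonaldehyde)
Product: 3 (2E)-6-methylhepta-2,6-dienal
Conditions: 2 (5 equiv), second-generation Hoveyda–Grubbs catalyst RuCl2(=CH-C6H4-2-O-i-Pr)(H2IMes) (2 mol%), CH2Cl2, 40 °C
Reagents that add atoms: none
Why: Olefin cross-metathesis engages only the monosubstituted alkene of 1 (the 1,1-disubstituted end is inert here) and the electron-poor enal partner gives the E-enal with loss of propene.

**Step 2**
Reactants: 3 (2E)-6-methylhepta-2,6-dienal; 4 ethyl glyoxylate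
Product: 7 (3S,4Z)-3-hydroxy-4-(4-methylpent-4-en-1-ylidene)oxolan-2-one, via formyl hydroxy ester 5 (not isolated), via diol ester 6 (not isolated)
Conditions: 4 (2 equiv), D-proline (30 mol%), imidazole (30 mol%), DMF, 4 °C, 48 h; then MeOH, CeCl3·7H2O, NaBH4, −40 °C; then 1 M HCl, THF, rt
Reagents that add atoms: none
Why: Proposed new method: D-proline converts enal 3 into its 2-aminodiene (dienamine), whose α-carbon (C10) adds to the very electrophilic aldehyde of 4 through the carboxylic-acid-organised Houk–List transition state to set C9 as S, and imidazole returns the resulting β,γ-unsaturated iminium to the conjugated E-enal 5 (CHO trans to C2), which is trapped by Luche reduction and acid lactonisation; the closest known reaction type is the proline/imidazole aza-Morita–Baylis–Hillman-type Mannich reaction of β-substituted enals with glyoxylate imines, the aldehyde-acceptor version on a linear γ-enolisable enal being unreported.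

**Step 3**
Reactants: 7 (3S,4Z)-3-hydroxy-4-(4-methylpent-4-en-1-ylidene)oxolan-2-one
Product: 8 (3S,4Z)-4-(4-methylpent-4-en-1-ylidene)oxolane-2,3-diol (anomer mixture)
Conditions: i-Bu2AlH (2.2 equiv), CH2Cl2, −78 °C; aq. KNaC4H4O6 work-up
Reagents that add atoms: none
Why: Lactone-to-lactol reduction stops at the aldehyde oxidation level because the tetrahedral aluminium hemiacetal survives at −78 °C until work-up, and the cyclic lactol keeps the allylic C9 centre from epimerising.

**Step 4**
Reactants: 8 (3S,4Z)-4-(4-methylpent-4-en-1-ylidene)oxolane-2,3-diol; 9 methyl propiolate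
Product: 10 methyl (4S,5S,6Z)-4,5-dihydroxy-6-(hydroxymethyl)-10-methylundeca-6,10-dien-2-ynoate
Conditions: 9 (2.5 equiv), LiN(SiMe3)2 (4.5 equiv), MgBr2·OEt2 (2 equiv), THF, −78 °C; aq. NH4Cl at −78 °C
Reagents that add atoms: none
Why: Acetylide addition to the ring-opened lactol dialkoxide proceeds through the five-membered magnesium chelate of the α-alkoxide aldehyde (Cram chelate model, attack anti to the alkenyl group; the alkoxide also suppresses enolisation at C9), giving the syn 8S,9S diol.

**Step 5**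
Reactants: 10 methyl (4S,5S,6Z)-4,5-dihydroxy-6-(hydroxymethyl)-10-methylundeca-6,10-dien-2-ynoate
Product: 11 methyl (4S,5S,6Z)-4,5-dihydroxy-10-methyl-6-{[(triethylsilyl)oxy]methyl}undeca-6,10-dien-2-ynoate
Conditions: Et3SiCl (1.05 equiv), imidazole (2 equiv), CH2Cl2, −40 °C
Reagents that add atoms: chlorotriethylsilane CC[Si](Cl)(CC)CC
Why: Silyl ether formation with one equivalent of silyl chloride at low temperature is selective for the primary allylic hydroxyl (C14) over the two secondary ones on steric grounds.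

**Step 6**
Reactants: 11 methyl (4S,5S,6Z)-4,5-dihydroxy-10-methyl-6-{[(triethylsilyl)oxy]methyl}undeca-6,10-dien-2-ynoate; 12 isobutyric anhydride
Product: 13 methyl (4S,5S,6Z)-10-methyl-4,5-bis[(2-methylpropanoyl)oxy]-6-{[(triethylsilyl)oxy]methyl}undeca-6,10-dien-2-ynoate
Conditions: 12 (3 equiv), DMAP (0.2 equiv), pyridine, CH2Cl2, 0 °C to rt
Reagents that add atoms: none
Why: DMAP-catalysed acyl transfer esterifies both secondary alcohols under mild base without touching either stereocentre.

**Step 7**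
Reactants: 13 the bis-isobutyrate ynoate; 14 2-(iodomethyl)-4,4,5,5-tetramethyl-1,3,2-dioxaborolane
Product: 16 methyl (2Z,4S,5S,6Z)-10-methyl-4,5-bis[(2-methylpropanoyl)oxy]-2-[(4,4,5,5-tetramethyl-1,3,2-dioxaborolan-2-yl)methyl]-6-{[(triethylsilyl)oxy]methyl}undeca-2,6,10-trienoate, via alkenylalane 15 (not isolated)
Conditions: i-Bu2AlH (1.2 equiv), HMPA (2.4 equiv), THF, −20 °C; then 14 (1.5 equiv), 0 °C
Reagents that add atoms: none
Why: The HMPA complex of i-Bu2AlH is a soft hydride that adds 1,4 and syn to the ynoate (conjugate hydroalumination) rather than 1,2 to the hindered isobutyrates, and the α-alumino acrylate 15 is alkylated by 14 with retention, so C8 ends cis to the ester in 16.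

**Step 8**
Reactants: 16 the allylboronate; 17 acrolein
Product: 19 (1S,2S,3Z)-1-[(2R,3S)-2-ethenyl-4-methylidene-5-oxooxolan-3-yl]-7-methyl-3-{[(triethylsilyl)oxy]methyl}octa-3,7-diene-1,2-diyl bis(2-methylpropanoate), via borate ester 18 (not isolated)
Conditions: 17 (5 equiv), BHT (cat.), toluene, 80 °C, sealed tube
Reagents that add atoms: none
Why: Thermal carbonyl allylboration runs through a closed chair (Zimmerman–Traxler) transition state with the acrolein vinyl group and the C8 substituent both equatorial, giving the 6,7-anti adduct (trans lactone once borate 18 closes onto the ester), and the aldehyde approaches C7 anti to the C8–C9 bond with H-8 eclipsing the alkene (allylic 1,3-strain, Felkin-type control), which sets 6R,7S.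

**Step 9**
Reactants: 19 the vinyl lactone triene
Product: 20 (6R,7S,8S,9S,1(10)Z,4Z)-8,9-bis(2-methylpropanoyloxy)-14-(triethylsilyloxy)germacra-1(10),4,11(13)-trien-12,6-olide
Conditions: second-generation Grubbs catalyst RuCl2(=CHPh)(PCy3)(H2IMes) (15 mol%), 1,4-benzoquinone (30 mol%), toluene (0.5 mM), 90 °C
Reagents that add atoms: none
Why: Ring-closing metathesis initiates at the vinyl group and closes onto the 1,1-disubstituted alkene with loss of ethene, the ten-membered ring accepts only the cis (Z) trisubstituted C4=C5 bond, and the electron-poor α-methylene lactone and the hindered C1=C10 alkene do not compete.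

**Step 10**
Reactants: 20 the silyl-protected germacranolide
Product: 22 (6R,7S,8S,9S,1(10)E,4Z)-8,9-bis(2-methylpropanoyloxy)-14-oxogermacra-1(10),4,11(13)-trien-12,6-olide (the target CNP0305839.3), via allylic alcohol 21 (not isolated)
Conditions: IBX (3 equiv), DMSO (wet), rt
Reagents that add atoms: none
Why: IBX in wet DMSO cleaves the primary triethylsilyl ether and oxidises the liberated allylic alcohol 21 in the same flask to the enal (hypervalent-iodine oxidation) without touching the esters, the lactone or any stereocentre.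

**Compound list**
1 | 2-methylhexa-1,5-diene | C=CCCC(C)=C | starting material
2 | (E)-but-2-enal (crotonaldehyde) | C/C=C/C=O | starting material
3 | (2E)-6-methylhepta-2,6-dienal | O=C/C=C/CCC(C)=C | intermediate
4 | ethyl glyoxylate (ethyl 2-oxoacetate) | CCOC(=O)C=O | starting material
5 | ethyl (2S,3E)-3-formyl-2-hydroxy-7-methylocta-3,7-dienoate | CCOC(=O)[C@@H](O)/C(C=O)=C\CCC(C)=C | intermediate (not isolated)
6 | ethyl (2S,3Z)-2-hydroxy-3-(hydroxymethyl)-7-methylocta-3,7-dienoate | CCOC(=O)[C@@H](O)/C(CO)=C\CCC(C)=C | intermediate (not isolated)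
7 | (3S,4Z)-3-hydroxy-4-(4-methylpent-4-en-1-ylidene)oxolan-2-one | O=C1[C@@H](O)/C(CO1)=C\CCC(C)=C | intermediate
8 | (3S,4Z)-4-(4-methylpent-4-en-1-ylidene)oxolane-2,3-diol (lactol carbon left open, anomer mixture) | OC1[C@@H](O)/C(CO1)=C\CCC(C)=C | intermediate
9 | methyl propiolate (methyl prop-2-ynoate) | C#CC(=O)OC | starting material
10 | methyl (4S,5S,6Z)-4,5-dihydroxy-6-(hydroxymethyl)-10-methylundeca-6,10-dien-2-ynoate | COC(=O)C#C[C@H](O)[C@@H](O)/C(CO)=C\CCC(C)=C | intermediate
11 | methyl (4S,5S,6Z)-4,5-dihydroxy-10-methyl-6-{[(triethylsilyl)oxy]methyl}undeca-6,10-dien-2-ynoate | COC(=O)C#C[C@H](O)[C@@H](O)/C(CO[Si](CC)(CC)CC)=C\CCC(C)=C | intermediate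
12 | isobutyric anhydride (2-methylpropanoic anhydride) | CC(C)C(=O)OC(=O)C(C)C | starting material
13 | methyl (4S,5S,6Z)-10-methyl-4,5-bis[(2-methylpropanoyl)oxy]-6-{[(triethylsilyl)oxy]methyl}undeca-6,10-dien-2-ynoate | COC(=O)C#C[C@H](OC(=O)C(C)C)[C@@H](OC(=O)C(C)C)/C(CO[Si](CC)(CC)CC)=C\CCC(C)=C | intermediate
14 | 2-(iodomethyl)-4,4,5,5-tetramethyl-1,3,2-dioxaborolane | ICB1OC(C)(C)C(C)(C)O1 | starting material
15 | methyl (2E,4S,5S,6Z)-2-[bis(2-methylpropyl)alumanyl]-10-methyl-4,5-bis[(2-methylpropanoyl)oxy]-6-{[(triethylsilyl)oxy]methyl}undeca-2,6,10-trienoate | COC(=O)/C([Al](CC(C)C)CC(C)C)=C\[C@H](OC(=O)C(C)C)[C@@H](OC(=O)C(C)C)/C(CO[Si](CC)(CC)CC)=C\CCC(C)=C | intermediate (not isolated)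
16 | methyl (2Z,4S,5S,6Z)-10-methyl-4,5-bis[(2-methylpropanoyl)oxy]-2-[(4,4,5,5-tetramethyl-1,3,2-dioxaborolan-2-yl)methyl]-6-{[(triethylsilyl)oxy]methyl}undeca-2,6,10-trienoate | COC(=O)/C(CB1OC(C)(C)C(C)(C)O1)=C\[C@H](OC(=O)C(C)C)[C@@H](OC(=O)C(C)C)/C(CO[Si](CC)(CC)CC)=C\CCC(C)=C | intermediate
17 | acrolein (prop-2-enal) | C=CC=O | starting material
18 | methyl (3S,4S,5S,6Z)-10-methyl-2-methylidene-4,5-bis[(2-methylpropanoyl)oxy]-3-{(1R)-1-[(4,4,5,5-tetramethyl-1,3,2-dioxaborolan-2-yl)oxy]prop-2-en-1-yl}-6-{[(triethylsilyl)oxy]methyl}undeca-6,10-dienoate | C=C(C(=O)OC)[C@@H]([C@H](OB1OC(C)(C)C(C)(C)O1)C=C)[C@H](OC(=O)C(C)C)[C@@H](OC(=O)C(C)C)/C(CO[Si](CC)(CC)CC)=C\CCC(C)=C | intermediate (not isolated)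
19 | (1S,2S,3Z)-1-[(2R,3S)-2-ethenyl-4-methylidene-5-oxooxolan-3-yl]-7-methyl-3-{[(triethylsilyl)oxy]methyl}octa-3,7-diene-1,2-diyl bis(2-methylpropanoate) | C=C1C(=O)O[C@H](C=C)[C@H]1[C@H](OC(=O)C(C)C)[C@@H](OC(=O)C(C)C)/C(CO[Si](CC)(CC)CC)=C\CCC(C)=C | intermediate
20 | (6R,7S,8S,9S,1(10)Z,4Z)-8,9-bis(2-methylpropanoyloxy)-14-(triethylsilyloxy)germacra-1(10),4,11(13)-trien-12,6-olide | C=C1C(=O)O[C@@H]2/C=C(/C)CC/C=C(/CO[Si](CC)(CC)CC)[C@H](OC(=O)C(C)C)[C@@H](OC(=O)C(C)C)[C@@H]12 | intermediate
21 | (6R,7S,8S,9S,1(10)Z,4Z)-14-hydroxy-8,9-bis(2-methylpropanoyloxy)germacra-1(10),4,11(13)-trien-12,6-olide | C=C1C(=O)O[C@@H]2/C=C(/C)CC/C=C(/CO)[C@H](OC(=O)C(C)C)[C@@H](OC(=O)C(C)C)[C@@H]12 | intermediate (not isolated)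
22 | (6R,7S,8S,9S,1(10)E,4Z)-8,9-bis(2-methylpropanoyloxy)-14-oxogermacra-1(10),4,11(13)-trien-12,6-olide | C=C1C(=O)O[C@@H]2/C=C(/C)CC/C=C(/C=O)[C@H](OC(=O)C(C)C)[C@@H](OC(=O)C(C)C)[C@@H]12 | target

**Step count and risks**
Total step count: 10. Longest linear sequence: 10 steps (1 and 2 to 22).

The three steps most likely to fail:

Step 2 (the proposed new dienamine aldol/isomerisation). Risks are γ- instead of α-attack, self-condensation of the enal, and low ee. The fallback uses known chemistry and sets out from 3. Conjugate transfer hydrogenation (Hantzsch ester, cat. dibenzylammonium trifluoroacetate) gives 6-methylhept-6-enal F1. The known diarylprolinol-catalysed direct cross-aldol of F1 with 4 (the enantiomer of α,α-bis[3,5-bis(trifluoromethyl)phenyl]prolinol that delivers the 2S carbinol) gives the anti aldol ethyl (2S,3R)-3-formyl-2-hydroxy-7-methyloct-7-enoate F2. Amine-catalysed α-selenenylation with N-(phenylselanyl)phthalimide gives ethyl (2R)-3-formyl-2-hydroxy-7-methyl-3-(phenylselanyl)oct-7-enoate F3. Oxidation with H2O2 and syn-elimination of the selenoxide away from the carbinol carbon returns the E-enal 5, where the route is rejoined (reduction and lactonisation to 7 as in step 2).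

Step 8 (allylboration/lactonisation). Risks are erosion of the alkene geometry of 16, slow thermal addition, and wrong facial selectivity at C7.

Step 9 (ring-closing metathesis to the strained ten-membered ring). Risks are dimerisation and stalled closure on the trans-fused lactone. The fallback inverts the order of ring formation and sets out from 16 (with 17). Sc(OTf)3-catalysed allylboration at −78 °C in toluene with neutral work-up stops at the open hydroxy ester methyl (3S,4S,5S,6Z)-3-[(1R)-1-hydroxyprop-2-en-1-yl]-10-methyl-2-methylidene-4,5-bis[(2-methylpropanoyl)oxy]-6-{[(triethylsilyl)oxy]methyl}undeca-6,10-dienoate F4. Ring-closing metathesis of this more flexible triene (the free allylic hydroxyl assists initiation) gives methyl (6R,7S,8S,9S,1(10)Z,4Z)-6-hydroxy-8,9-bis(2-methylpropanoyloxy)-14-(triethylsilyloxy)germacra-1(10),4,11(13)-trien-12-oate F5. PPTS in toluene at 60 °C then closes the lactone to give 20, where the route is rejoined.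

**Further compounds**
F1 | step 2 | 6-methylhept-6-enal | O=CCCCCC(C)=C
F2 | step 2 | ethyl (2S,3R)-3-formyl-2-hydroxy-7-methyloct-7-enoate | CCOC(=O)[C@@H](O)[C@H](C=O)CCCC(C)=C
F3 | step 2 | ethyl (2R)-3-formyl-2-hydroxy-7-methyl-3-(phenylselanyl)oct-7-enoate (both C3 epimers) | CCOC(=O)[C@@H](O)C(C=O)([Se]c1ccccc1)CCCC(C)=C
F4 | step 9 | methyl (3S,4S,5S,6Z)-3-[(1R)-1-hydroxyprop-2-en-1-yl]-10-methyl-2-methylidene-4,5-bis[(2-methylpropanoyl)oxy]-6-{[(triethylsilyl)oxy]methyl}undeca-6,10-dienoate | C=C(C(=O)OC)[C@@H]([C@H](O)C=C)[C@H](OC(=O)C(C)C)[C@@H](OC(=O)C(C)C)/C(CO[Si](CC)(CC)CC)=C\CCC(C)=C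
F5 | step 9 | methyl (6R,7S,8S,9S,1(10)Z,4Z)-6-hydroxy-8,9-bis(2-methylpropanoyloxy)-14-(triethylsilyloxy)germacra-1(10),4,11(13)-trien-12-oate | C=C(C(=O)OC)[C@H]1[C@H](O)/C=C(/C)CC/C=C(/CO[Si](CC)(CC)CC)[C@H](OC(=O)C(C)C)[C@H]1OC(=O)C(C)C
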